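The route rests on cutting the C2–C3 bond of the dimethylpyran ring D (chromene numbering). This reduces ring D to an isopropyl ether on O1 and an ethynyl group on C4a of ring B. The key step exploits the fully substituted, oxygen-bearing C2. In the precursor it is a tertiary, hydridic C–H, while alkyne carbon C4 is benzylic and flanked by the two oxygens of ring B. PtI4 triggers a 1,5-hydride shift from that C–H to C4. Vinylplatinum carbon C3 then closes onto oxocarbenium carbon C2, an atom-neutral isomerisation to the chromene. Suzuki union with rings A and C, dynamic kinetic transfer hydrogenation and reoxidation set C3 of ring C as R.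

Key step: step 5

Assumption: the sense of induction in step 9 is taken from the usual aryl ketone model for this catalyst family, in which the (R,R)-catalyst gives the R benzylic alcohol of chroman-4-ones. The mirror-image catalyst is equally available. C3 of ring C is epimerisable, so it is set late and afterwards meets only buffered, near-neutral conditions.

Step 1
Reactants: 1 4-bromoresorcinol
Product: 2 2-bromo-5-isopropoxyphenol
Conditions: 2-bromopropane (1.0 equiv), K2CO3 (1.0 equiv), DMF, 50 °C
Reagents that add atoms: 2-bromopropane CC(C)Br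
Why: Williamson ether synthesis: under equilibrating carbonate conditions the hindered secondary bromide should be taken by the freer and more nucleophilic phenoxide para to bromine, not by the oxygen that is shielded and deactivated by the ortho bromine.

Step 2
Reactants: 2 2-bromo-5-isopropoxyphenol
Product: 3 3-bromo-2-hydroxy-6-isopropoxybenzaldehyde
Conditions: MgCl2, Et3N, paraformaldehyde, MeCN, reflux; dilute HCl work-up
Reagents that add atoms: formaldehyde (as paraformaldehyde) C=O
Why: Casnati–Skattebøl ortho-formylation: the magnesium phenoxide delivers formaldehyde only ortho to its own oxygen, one ortho site is blocked by bromine, so the carbon between the two oxygens is the only one that can react, and a second formaldehyde oxidises the benzylic alkoxide to the aldehyde by hydride transfer.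

Step 3
Reactants: 3 3-bromo-2-hydroxy-6-isopropoxybenzaldehyde
Product: 4 3-bromo-6-isopropoxy-2-(triisopropylsilyloxy)benzaldehyde
Conditions: i-Pr3SiOTf, 2,6-lutidine, CH2Cl2, 0 °C to rt
Reagents that add atoms: triisopropylsilyl triflate CC(C)[Si](C(C)C)(C(C)C)OS(=O)(=O)C(F)(F)F
Why: Silyl ether formation with a silyl triflate, reactive enough for a chelated and doubly flanked phenol; the triisopropylsilyl group is chosen because it has no hydridic C–H next to oxygen, makes the oxygen a poor nucleophile and leaves with buffered fluoride at the end.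

Step 4
Reactants: 4 3-bromo-6-isopropoxy-2-(triisopropylsilyloxy)benzaldehyde
Product: 5 1-bromo-3-ethynyl-4-isopropoxy-2-(triisopropylsilyloxy)benzene
Conditions: Me3SiCHN2, LiN(i-Pr)2, THF, −78 °C; then 4, −78 °C to rt
Reagents that add atoms: trimethylsilyldiazomethane C[Si](C)(C)C=[N+]=[N-]
Why: Colvin rearrangement (addition of lithiated trimethylsilyldiazomethane, Peterson-type loss of silanolate, loss of N2 and 1,2-hydrogen shift of the alkylidene carbene) gives the terminal alkyne in an aprotic medium that spares the aryl silyl ether and the aryl bromide.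

Step 5
Reactants: 5 1-bromo-3-ethynyl-4-isopropoxy-2-(triisopropylsilyloxy)benzene
Product: 6 6-bromo-2,2-dimethyl-5-(triisopropylsilyloxy)-2H-chromene
Conditions: PtI4 (10 mol %), 4 Å molecular sieves, MeCN, 100 °C, sealed vessel
Reagents that add atoms: none
Why: Proposed new method: PtI4 binds the terminal alkyne and slips toward C3, so that C4 becomes a benzylic cationic centre stabilised by the two flanking oxygens of ring B, and the tertiary methine hydrogen of the isopropyl ether moves to C4 as hydride through a six-membered transition state (1,5-hydride shift), which leaves an oxocarbenium ion at C2 and a vinylplatinum carbon at C3. C3 then attacks C2 and releases platinum, so the C2–C3 bond, the fully substituted carbon and the C3=C4 alkene arise in one redox-neutral isomerisation. The closest known reaction types are the platinum- or gold-catalysed hydride-shift hydroalkylation of unactivated terminal alkynes by dialkyl ethers and the Lewis-acid-catalysed hydride shift and ring closure of ortho-alkoxybenzylidene malonates to chromans; the pairing of an aryl isopropyl ether donor with an ortho-ethynyl acceptor is what has not been shown. Ring D closes in a 6-endo-trig mode at the oxocarbenium ion (O1 and both alkene carbons lie inside the new ring), while closure through C4 to a five-membered ring would need a primary platinum carbene and runs against the polarisation of the electron-rich styrenyl unit. No stereocentre is formed. The step needs hydride transfer to outrun attack of an ether oxygen on the alkyne and needs a single hydride donor: the triisopropylsilyl ether has no hydridic C–H within reach and shields a weakly nucleophilic oxygen, the 1,5 geometry allows delivery to C4 only, the C–Br bond is inert to PtI4 and molecular sieves hold back alkyne hydration.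

Step 6
Reactants: 7 2',4',6'-trihydroxyacetophenone
Product: 8 1-[2-hydroxy-4,6-bis(triisopropylsilyloxy)phenyl]ethanone
Conditions: i-Pr3SiCl (2.1 equiv), imidazole, DMF, rt
Reagents that add atoms: triisopropylsilyl chloride CC(C)[Si](Cl)(C(C)C)C(C)C
Why: Silyl ether formation: the para hydroxyl and one ortho hydroxyl react, whereas the last hydroxyl is locked in a hydrogen bond to the ketone and crowded, so silylation should stop at the bis-ether.

Step 7
Reactants: 8 1-[2-hydroxy-4,6-bis(triisopropylsilyloxy)phenyl]ethanone
Product: 10 3-iodo-5,7-bis(triisopropylsilyloxy)-4H-chromen-4-one, via enaminone 9 (not isolated)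
Conditions: Me2NCH(OMe)2, toluene, 90 °C; evaporate; I2, CHCl3, rt
Reagents that add atoms: N,N-dimethylformamide dimethyl acetal COC(OC)N(C)C; iodine II
Why: Enaminone condensation followed by iodine-induced cyclisation (α-iodination of the enaminone, 6-endo attack of the free phenol and loss of dimethylamine), the standard entry to 3-iodochromones.

Step 8
Reactants: 6 6-bromo-2,2-dimethyl-5-(triisopropylsilyloxy)-2H-chromene; 10 3-iodo-5,7-bis(triisopropylsilyloxy)-4H-chromen-4-one
Product: 12 3-[2,2-dimethyl-5-(triisopropylsilyloxy)-2H-chromen-6-yl]-5,7-bis(triisopropylsilyloxy)-4H-chromen-4-one, via lithium aryltriisopropoxyborate 11 (not isolated)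
Conditions: 6, B(Oi-Pr)3, THF/toluene, −78 °C, then n-BuLi, to rt; then 10, Pd(OAc)2, XPhos, aq K3PO4, 40 °C
Reagents that add atoms: triisopropyl borate CC(C)OB(OC(C)C)OC(C)C and n-butyllithium [Li]CCCC (their atoms are kept only in 11)
Why: Bromine–lithium exchange with in situ borate quench followed by Suzuki–Miyaura coupling: the borate ester present from the start traps the aryllithium before the silyl group can migrate from oxygen to carbon, and the preformed ate complex transmetalates at 40 °C under conditions mild enough for the silyl ethers and the iodochromone.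

Step 9
Reactants: 12 3-[2,2-dimethyl-5-(triisopropylsilyloxy)-2H-chromen-6-yl]-5,7-bis(triisopropylsilyloxy)-4H-chromen-4-one
Product: 14 (3R,4R)-3-[2,2-dimethyl-5-(triisopropylsilyloxy)-2H-chromen-6-yl]-5,7-bis(triisopropylsilyloxy)chroman-4-ol, via racemic isoflavanone 13 (not isolated)
Conditions: RuCl[(R,R)-TsDPEN](p-cymene) (5 mol %), HCO2H/Et3N (1:1), EtOAc, 40 °C
Reagents that add atoms: none
Why: Noyori–Ikariya asymmetric transfer hydrogenation with dynamic kinetic resolution: ruthenium hydride first reduces the polarised C2=C3 bond of ring C (the unpolarised ring D alkene is left alone), Et3N racemises 13 through its enol, and the (R,R)-catalyst reduces only the 3R ketone from the face anti to the aryl group, which fixes C4 as R by catalyst control and C3 as R through the cis relationship.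

Step 10
Reactants: 14 (3R,4R)-3-[2,2-dimethyl-5-(triisopropylsilyloxy)-2H-chromen-6-yl]-5,7-bis(triisopropylsilyloxy)chroman-4-ol
Product: 15 (3R)-3-[2,2-dimethyl-5-(triisopropylsilyloxy)-2H-chromen-6-yl]-5,7-bis(triisopropylsilyloxy)chroman-4-one
Conditions: Dess–Martin periodinane, NaHCO3, CH2Cl2, 0 °C
Reagents that add atoms: none
Why: Dess–Martin oxidation under bicarbonate buffer removes the auxiliary C4 stereocentre without acid or base strong enough to enolise the new ketone, so C3 should keep its R configuration.

Step 11
Reactants: 15 (3R)-3-[2,2-dimethyl-5-(triisopropylsilyloxy)-2H-chromen-6-yl]-5,7-bis(triisopropylsilyloxy)chroman-4-one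
Product: 16 (3R)-5,7-dihydroxy-3-(5-hydroxy-2,2-dimethyl-2H-chromen-6-yl)chroman-4-one (target)
Conditions: Bu4NF (3.3 equiv), AcOH (4 equiv), THF, 0 °C to rt; pH 6–7 buffer work-up
Reagents that add atoms: none
Why: Fluoride-induced desilylation: acetic acid buffering protonates each phenoxide as it forms, so that the medium never becomes basic enough to epimerise C3 of ring C, and the ring D alkene is inert to fluoride.

Compound list
1 | 4-bromoresorcinol (4-bromobenzene-1,3-diol) | Oc1ccc(Br)c(O)c1 | starting material
2 | 2-bromo-5-isopropoxyphenol | CC(C)Oc1ccc(Br)c(O)c1 | intermediate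
3 | 3-bromo-2-hydroxy-6-isopropoxybenzaldehyde | CC(C)Oc1ccc(Br)c(O)c1C=O | intermediate
4 | 3-bromo-6-isopropoxy-2-(triisopropylsilyloxy)benzaldehyde | CC(C)Oc1ccc(Br)c(O[Si](C(C)C)(C(C)C)C(C)C)c1C=O | intermediate
5 | 1-bromo-3-ethynyl-4-isopropoxy-2-(triisopropylsilyloxy)benzene | C#Cc1c(OC(C)C)ccc(Br)c1O[Si](C(C)C)(C(C)C)C(C)C | intermediate
6 | 6-bromo-2,2-dimethyl-5-(triisopropylsilyloxy)-2H-chromene | CC1(C)C=Cc2c(O1)ccc(Br)c2O[Si](C(C)C)(C(C)C)C(C)C | intermediate
7 | 2',4',6'-trihydroxyacetophenone | CC(=O)c1c(O)cc(O)cc1O | starting material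
8 | 1-[2-hydroxy-4,6-bis(triisopropylsilyloxy)phenyl]ethanone | CC(=O)c1c(O)cc(O[Si](C(C)C)(C(C)C)C(C)C)cc1O[Si](C(C)C)(C(C)C)C(C)C | intermediate
9 | (E)-3-(dimethylamino)-1-[2-hydroxy-4,6-bis(triisopropylsilyloxy)phenyl]prop-2-en-1-one (enaminone, not isolated) | CN(C)/C=C/C(=O)c1c(O)cc(O[Si](C(C)C)(C(C)C)C(C)C)cc1O[Si](C(C)C)(C(C)C)C(C)C | intermediate
10 | 3-iodo-5,7-bis(triisopropylsilyloxy)-4H-chromen-4-one | O=c1c(I)coc2cc(O[Si](C(C)C)(C(C)C)C(C)C)cc(O[Si](C(C)C)(C(C)C)C(C)C)c12 | intermediate
11 | lithium [2,2-dimethyl-5-(triisopropylsilyloxy)-2H-chromen-6-yl]triisopropoxyborate (not isolated) | [Li+].CC(C)O[B-](OC(C)C)(OC(C)C)c1ccc2OC(C)(C)C=Cc2c1O[Si](C(C)C)(C(C)C)C(C)C | intermediate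
12 | 3-[2,2-dimethyl-5-(triisopropylsilyloxy)-2H-chromen-6-yl]-5,7-bis(triisopropylsilyloxy)-4H-chromen-4-one | CC1(C)C=Cc2c(O1)ccc(c2O[Si](C(C)C)(C(C)C)C(C)C)c3coc4cc(O[Si](C(C)C)(C(C)C)C(C)C)cc(O[Si](C(C)C)(C(C)C)C(C)C)c4c3=O | intermediate
13 | racemic 3-[2,2-dimethyl-5-(triisopropylsilyloxy)-2H-chromen-6-yl]-5,7-bis(triisopropylsilyloxy)chroman-4-one (not isolated) | CC1(C)C=Cc2c(O1)ccc(c2O[Si](C(C)C)(C(C)C)C(C)C)C3COc4cc(O[Si](C(C)C)(C(C)C)C(C)C)cc(O[Si](C(C)C)(C(C)C)C(C)C)c4C3=O | intermediate
14 | (3R,4R)-3-[2,2-dimethyl-5-(triisopropylsilyloxy)-2H-chromen-6-yl]-5,7-bis(triisopropylsilyloxy)chroman-4-ol (cis) | CC1(C)C=Cc2c(O1)ccc(c2O[Si](C(C)C)(C(C)C)C(C)C)[C@@H]3COc4cc(O[Si](C(C)C)(C(C)C)C(C)C)cc(O[Si](C(C)C)(C(C)C)C(C)C)c4[C@@H]3O | intermediate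
15 | (3R)-3-[2,2-dimethyl-5-(triisopropylsilyloxy)-2H-chromen-6-yl]-5,7-bis(triisopropylsilyloxy)chroman-4-one | CC1(C)C=Cc2c(O1)ccc(c2O[Si](C(C)C)(C(C)C)C(C)C)[C@@H]3COc4cc(O[Si](C(C)C)(C(C)C)C(C)C)cc(O[Si](C(C)C)(C(C)C)C(C)C)c4C3=O | intermediate
16 | (3R)-5,7-dihydroxy-3-(5-hydroxy-2,2-dimethyl-2H-chromen-6-yl)chroman-4-one | CC1(C)C=Cc2c(ccc([C@@H]3COc4cc(O)cc(O)c4C3=O)c2O)O1 | target

Total steps: 11. Longest linear sequence: 9 (steps 1–5 and 8–11).

Steps most likely to fail

**Step 5 (Proposed new method).**
- An aryl ether oxygen stabilises the oxocarbenium ion less than a dialkyl ether does, so the hydride shift may be too slow.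
- Three processes could then take over: attack of an ether oxygen on the activated alkyne with loss of its alkyl or silyl group, alkyne hydration, or proton loss from the oxocarbenium ion after the hydride shift.
- The fallback uses known chemistry, closes the same bond, sets out from aldehyde 4 and comes back at 6.
- Pinnick oxidation (NaClO2, NaH2PO4, 2-methyl-2-butene) gives 3-bromo-6-isopropoxy-2-(triisopropylsilyloxy)benzoic acid F1.
- Oxalyl chloride with catalytic DMF gives 3-bromo-6-isopropoxy-2-(triisopropylsilyloxy)benzoyl chloride F2.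
- Diazomethane with Et3N gives 1-[3-bromo-6-isopropoxy-2-(triisopropylsilyloxy)phenyl]-2-diazoethanone F3.
- Rh2(OAc)4 in CH2Cl2 forms the rhodium carbenoid, which inserts into the tertiary C–H next to the ether oxygen. This closes C2–C3 to 6-bromo-2,2-dimethyl-5-(triisopropylsilyloxy)chroman-4-one F4. Carbenoid C–H insertion next to an aryl ether oxygen is a known way to chroman-4-ones.
- NaBH4 gives racemic 6-bromo-2,2-dimethyl-5-(triisopropylsilyloxy)chroman-4-ol F5, and catalytic p-TsOH in warm toluene dehydrates it to 6.

**Step 9.**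
- The peri silyloxy group at C5 and the ortho-silyloxyaryl group at C3 crowd the ketone, so carbonyl reduction may be slow or poorly face-selective.
- Racemisation of the slow enantiomer may lag behind reduction, and the electron-rich benzylic alcohol may ionise in the formic acid medium.
- The fallback sets C3 by enantioselective protonation instead of reduction. It sets out from 12 and comes back at 15, so step 10 is no longer needed.
- Conjugate reduction of 12 with LiBH(s-Bu)3 in THF at −78 °C and trapping of the enolate with allyl chloroformate gives allyl 3-[2,2-dimethyl-5-(triisopropylsilyloxy)-2H-chromen-6-yl]-5,7-bis(triisopropylsilyloxy)-2H-chromen-4-yl carbonate F6.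
- Pd2(dba)3 and (S)-t-Bu-PHOX, with Meldrum's acid as proton donor and allyl acceptor, then effect decarboxylative asymmetric protonation of the palladium enolate to 15. The ligand enantiomer is chosen for the R product.

**Step 8.**
- The silyl group may migrate from oxygen to the lithiated carbon.
- The electron-rich borate may undergo protodeboronation.
- Transmetalation next to the bulky ortho silyloxy group may be slow.
- The fallback forms the same bond by enolate arylation, without any organoboron species. It sets out from bromide 6 and comes back at 13.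
- Commercial 5,7-dihydroxychroman-4-one F7 is silylated (i-Pr3SiOTf, 2,6-lutidine, CH2Cl2) to 5,7-bis(triisopropylsilyloxy)chroman-4-one F8.
- Palladium-catalysed α-arylation of F8 with 6 (Pd(OAc)2, P(t-Bu)3·HBF4, K3PO4, toluene, 90 °C) gives racemic isoflavanone 13. It is isolated in this case and enters step 9 at the carbonyl reduction stage.

Further compounds
F1 | step 5 | 3-bromo-6-isopropoxy-2-(triisopropylsilyloxy)benzoic acid | CC(C)Oc1ccc(Br)c(O[Si](C(C)C)(C(C)C)C(C)C)c1C(=O)O
F2 | step 5 | 3-bromo-6-isopropoxy-2-(triisopropylsilyloxy)benzoyl chloride | CC(C)Oc1ccc(Br)c(O[Si](C(C)C)(C(C)C)C(C)C)c1C(=O)Cl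
F3 | step 5 | 1-[3-bromo-6-isopropoxy-2-(triisopropylsilyloxy)phenyl]-2-diazoethanone | CC(C)Oc1ccc(Br)c(O[Si](C(C)C)(C(C)C)C(C)C)c1C(=O)C=[N+]=[N-]
F4 | step 5 | 6-bromo-2,2-dimethyl-5-(triisopropylsilyloxy)chroman-4-one | CC1(C)CC(=O)c2c(O1)ccc(Br)c2O[Si](C(C)C)(C(C)C)C(C)C
F5 | step 5 | racemic 6-bromo-2,2-dimethyl-5-(triisopropylsilyloxy)chroman-4-ol | CC1(C)CC(O)c2c(O1)ccc(Br)c2O[Si](C(C)C)(C(C)C)C(C)C
F6 | step 9 | allyl 3-[2,2-dimethyl-5-(triisopropylsilyloxy)-2H-chromen-6-yl]-5,7-bis(triisopropylsilyloxy)-2H-chromen-4-yl carbonate | C=CCOC(=O)OC1=C(c2ccc3OC(C)(C)C=Cc3c2O[Si](C(C)C)(C(C)C)C(C)C)COc2cc(O[Si](C(C)C)(C(C)C)C(C)C)cc(O[Si](C(C)C)(C(C)C)C(C)C)c12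
F7 | step 8 | 5,7-dihydroxychroman-4-one | O=C1CCOc2cc(O)cc(O)c12
F8 | step 8 | 5,7-bis(triisopropylsilyloxy)chroman-4-one | O=C1CCOc2cc(O[Si](C(C)C)(C(C)C)C(C)C)cc(O[Si](C(C)C)(C(C)C)C(C)C)c12
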